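## Analysis of the target

The target 11 is a diarylmethane. Ring A is a pentasubstituted benzene (C1 CH2OH, C2 CH2Ar, C3 OH, C4 OH, C5 Br, C6 H) and ring B is a 3-bromo-4-hydroxyphenyl group attached through the C2 methylene. There is no stereocentre and no axis of chirality, so the problem is purely one of regiochemistry on ring A, where five adjacent carbons carry five different substituents. The sensitive groups are the free catechol of ring A (air oxidation, metal chelation), the two aryl bromides (metal exchange, hydrogenolysis) and above all the C1 hydroxymethyl group. That group sits para to the C4 hydroxyl and ionizes easily to a p-quinone methide under acid or heat. Electrophilic substitution on a preformed catechol or veratrole ring does not give this pattern: the benzyl group must enter at C2, between an oxygen-bearing carbon and C1, and bromine must go to C5 and not to C6. The strategy rests on the fact that C2 to C6 of ring A (benzylic carbon on C2, oxygen on C3 and C4, hydrogen on C5 and C6) are the five carbons of a 2-benzyl-3-hydroxy-4H-pyran-4-one with the same numbering. Replacing the pyranone ring oxygen by one carbon that carries an ester therefore creates C1 together with its future hydroxymethyl group. The pyranone C4 carbonyl then emerges as a free phenol next to a C3 methyl ether, and in this vanillate pattern C5 is the only open position ortho or para to the free hydroxyl.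

## Retrosynthetic reasoning

**11 to 10.** The hydroxymethyl group at C1 is taken back to the methyl ester of 10; no skeletal bond is cut. The p-hydroxybenzyl alcohol is the most fragile part of the target, so it is generated last and under basic conditions. Until then the ester deactivates ring A and cannot ionize. The forward step is a hydride reduction that must tolerate three free phenols and two aryl bromides.

**10 to 9.** The two O–CH3 bonds (C3 of ring A and C4 of ring B) are cut. The methyl groups are kept up to this point because they distinguish O3 from O4 and keep ring B less reactive than ring A during bromination. They are removed before the reduction so that the benzylic alcohol never meets a strong Lewis acid. The forward step must cleave two aryl methyl ethers and leave the methyl ester.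

**9 to 8.** The C5–Br bond is cut. In 8 the free C4 hydroxyl has C3 blocked by the methoxy group and its para position C1 blocked by the ester, so C5 is the only activated site. Introducing this bromine late also keeps a vinylic bromide out of the ring-forming step. The forward reaction must brominate the phenolic ring A once and leave the bromoanisole ring B alone.

**8 to 5 and 6.** The C1–C2 and C1–C6 bonds are cut, which removes C1 with its ester and leaves C2 to C6 as the carbon skeleton of pyranone 5, with the ring oxygen in the place of C1. This is the disconnection of choice because C1 is the only ring carbon that carries neither a heteroatom nor the benzyl group, and because the remaining five carbons with all their substituents are a simple heterocycle. The one-carbon partner must be a carbon nucleophile that can afterwards condense with a ketone and carry the ester, which is phosphonoacetate 6. The forward reaction has to add 6 to the pyranone, open the ring to the acyclic intermediate 7 and close the carbocycle. The position of the first attack does not matter, since the new carbon ends between C2 and C6 either way.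

**5 to 4.** The O–CH3 bond at C3 is cut. The methyl ether is needed for two reasons. A free enolic hydroxyl would be deprotonated in the key step and would make the pyranone an unreactive anion. The ether also provides the later O3/O4 differentiation.

**4 to 3.** The benzylic C–H bond is traced back to a C–OH bond. Carbinol 3 is the aldol retron, and its hydroxyl sits on a carbon that is flanked by an electron-rich arene and an enol, so it should be removable by ionic reduction.

**3 to 1 and 2.** The bond between pyranone C2 and the benzylic carbon is cut. C2 is the only nucleophilic carbon of 1 (ortho to the enolic hydroxyl), and aldehyde 2 brings ring B with its bromine and its protected phenol already in place. The forward reaction is a base-mediated aldol addition.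

## Alternatives that were turned down

**Alternative 1:** Ring A would be cut at C1–C2 and C3–C4 and traced to a furan and an alkyne joined by an ether tether: racemic 4-bromo-2-({[1-(3-bromo-4-triisopropylsilyloxyphenyl)prop-2-yn-1-yl]oxy}methyl)furan A1.
- **Forward key step:** a trivalent gold halide catalyst would isomerize A1. The furan attacks the activated alkyne, the furan ring opens to a carbonyl-substituted gold carbene, and arene oxide formation and opening give the phenol. The benzene ring and the fused dihydrofuran ring of racemic 6-bromo-3-(3-bromo-4-triisopropylsilyloxyphenyl)-1,3-dihydroisobenzofuran-4-ol A2 would close in one operation.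
- **For it:** the reaction type is established for furfuryl propargyl ethers, it is catalytic and fully atom-economical, both bromines come in with the building blocks, and the tether guarantees the ortho relationship of the C1 and C2 carbon substituents.
- **Against it:** the furan oxygen ends on C3 only, so C4 of ring A is a CH in A2. The second catechol oxygen would have to be added late by ortho-oxidation of an electron-rich bromophenol. The diarylmethyl C–O bond of the cyclic ether must then be cleaved reductively without touching the other benzylic C–O bond. The propargylic ether of A1 carries an electron-rich aryl group and can ionize under the Lewis-acidic catalyst, and the bromine lowers the nucleophilicity of the furan. Ether assembly from two non-commercial halves, cyclization, oxygenation, ring opening and desilylation make it longer than seven steps.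
- **Comparison:** it is stronger on precedent for the key step and on bromine placement. The chosen route offers a key-step product that already carries both ring A oxygens in the right places, and a bromination whose site is fixed by the substitution pattern.

**Alternative 2:** The C1–C(carboxyl) and C2–C(benzylic) bonds would both be cut, leading to the C1–C2 aryne of ring A. The aryne precursor is 4-bromo-2,3-dimethoxy-6-(trimethylsilyl)phenyl trifluoromethanesulfonate A3, and the partners are tert-butyl isocyanide A4 and aldehyde 2.
- **Forward key step:** fluoride would release the aryne. A4 adds at C1, remote from the C3 methoxy group, the C2 aryl anion adds to aldehyde 2, and the alkoxide closes on the nitrilium carbon. The product is racemic N-tert-butyl-6-bromo-3-(3-bromo-4-methoxyphenyl)-4,5-dimethoxy-3H-isobenzofuran-1-imine A5.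
- **For it:** this is a known three-component coupling, 3-alkoxyarynes reliably take nucleophiles at the distal carbon, all five ring A substituents are in place after one step, no aromatic bromination is needed, and it uses the same aldehyde 2.
- **Against it:** A3 is itself a pentasubstituted benzene. Its preparation needs several regiocontrolled steps and must place silicon and triflate next to an aryl bromide, where halogen–metal exchange and halogen migration are threats. After the coupling, the imidate must be hydrolysed to the lactone, the benzylic C–O bond and the carboxyl carbon must be reduced, and three methyl ethers must be cleaved close to the sensitive hydroxymethyl stage. The total is near ten steps.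
- **Comparison:** it is stronger on precedent and on the fact that every ring A substituent is fixed by the building block. The chosen route is shorter, starts from three simple commercial compounds, and has no polysubstituted benzene to prepare.

**Alternative 3:** Ring A would be cut at C1–C2 and C5–C6 into a four-carbon diene and a two-carbon dienophile. 5-(3-Bromo-4-methoxyphenyl)pentane-2,3-dione A6 would be bis-silylated to (3Z)-5-(3-bromo-4-methoxyphenyl)-2,3-bis(trimethylsilyloxy)penta-1,3-diene A7.
- **Forward key step:** A7 would undergo a (4+2) cycloaddition with methyl propiolate A8. A quinone oxidant added to the same flask would aromatize the cyclohexadiene to methyl 2-(3-bromo-4-methoxybenzyl)-3,4-bis(trimethylsilyloxy)benzoate A9.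
- **For it:** the cycloaddition is a well-understood reaction type, both catechol oxygens come from the diketone, and the silyl ethers come off under far milder conditions than methyl ethers.
- **Against it:** the two silyloxy groups on C3 and C4 direct the unsymmetrical dienophile in opposite senses. The regiochemistry therefore rests on the C2 alkyl terminus alone, and the isomer with the ester on C6 is to be expected as well. Only the geometrical isomer of A7 with the benzylic substituent pointing outward can reach the reactive s-cis conformation, and bis-silylation of A6 gives no control over it. A7 is hydrolytically labile and A6 needs its own short synthesis. Most important, O3 and O4 are not differentiated after the key step, so bromination has no structural bias between C5 (ortho to O4) and C6 (para to O3).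
- **Comparison:** it is stronger in the familiarity of its key step and in the mildness of the catechol deprotection. The chosen route offers the O3/O4 differentiation that fixes the bromination site, a ring closure that cannot give a regioisomer, and fewer steps.

Key step: step 4

Remark: the target has no stereocentre. The only stereocentre met on the way, the carbinol carbon of 3, is formed as a racemate and removed in step 2.

## Route

Step 1
Reactants: 1 pyromeconic acid (3-hydroxy-4H-pyran-4-one); 2 3-bromo-4-methoxybenzaldehyde
Product: 3 2-[(3-bromo-4-methoxyphenyl)(hydroxy)methyl]-3-hydroxy-4H-pyran-4-one (racemic)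
Conditions: DABCO (1.0 equiv), 2 (1.2 equiv), 1,4-dioxane–H2O (1:1), 25 °C; then AcOH to pH 5
Reagents that add atoms: none
Why: Base-mediated aldol addition of a 3-hydroxy-4-pyranone; the anion of 1 is C-nucleophilic only at C2, ortho to the enolic hydroxyl, and aldehyde 2 cannot enolize, so one adduct should form; the carbinol stereocentre is racemic and is removed in step 2.

Step 2
Reactants: 3 2-[(3-bromo-4-methoxyphenyl)(hydroxy)methyl]-3-hydroxy-4H-pyran-4-one
Product: 4 2-(3-bromo-4-methoxybenzyl)-3-hydroxy-4H-pyran-4-one
Conditions: Et3SiH (3 equiv), CF3CO2H (10 equiv), CH2Cl2, 0 → 25 °C
Reagents that add atoms: none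
Why: Ionic hydrogenation (ionic deoxygenation); loss of water gives a cation stabilized by the p-methoxyphenyl group and by the enol oxygen on C3, which the silane should reduce, while the aryl bromide and the pyranone are inert to these conditions.

Step 3
Reactants: 4 2-(3-bromo-4-methoxybenzyl)-3-hydroxy-4H-pyran-4-one
Product: 5 2-(3-bromo-4-methoxybenzyl)-3-methoxy-4H-pyran-4-one
Conditions: MeI (1.5 equiv), K2CO3 (2 equiv), acetone, 56 °C
Reagents that add atoms: iodomethane, CI
Why: Williamson O-methylation of the acidic enolic hydroxyl, as in the methylation of maltol; the carbonate is too weak to deprotonate the benzylic methylene.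

Step 4
Reactants: 5 2-(3-bromo-4-methoxybenzyl)-3-methoxy-4H-pyran-4-one; 6 trimethyl phosphonoacetate
Product: 8 methyl 2-(3-bromo-4-methoxybenzyl)-4-hydroxy-3-methoxybenzoate, via ring-opened keto phosphonate enolate 7 (not isolated)
Conditions: 6 (2.5 equiv), NaH (2.5 equiv), THF, 0 °C; then 5, 25 → 66 °C; aq. HCl work-up
Reagents that add atoms: none
Why: Proposed new method: the sodium carbanion of 6 should add in a conjugate sense to the unsubstituted C6 of 5, the 2H-pyran adduct should open by β-elimination of the ring oxygen to the diketone enolate 7, and after proton transfer the phosphonate-stabilized carbanion should attack the C2 ketone and expel dimethyl phosphate (intramolecular Horner–Wadsworth–Emmons olefination), which forms C1–C6 and C1–C2 and leaves a cyclohexa-2,4-dienone that enolizes to the C4 phenol. The closest known reaction types are the base-mediated conversion of 4-pyranones into 4-nitrophenols with nitromethane and the conversion of pyrylium salts into benzenes with phosphorus ylides, in which a one-carbon nucleophile likewise takes the place of the ring oxygen. The carbocycle closes by an anionic 6-exo-trig addition of C1 to the C2 carbonyl, made irreversible by phosphate loss and aromatization; the Z geometry at C5=C6 needed for closure is accessible because the open form and the 2H-pyran interconvert and the dienolate is delocalized. No stereocentre is created, and the two transient sp3 centres of 7 disappear on aromatization. The step needs chemoselectivity for conjugate addition over olefination of the C4 carbonyl, which the vinylogous ester character of that carbonyl should secure, and it is indifferent to the site of attack because addition at C2 instead of C6 places the new carbon between the same two atoms. The product phenol consumes a second equivalent of base, hence the excess of the anion, and refluxing THF is preferred to hotter dipolar solvents so that the phenoxide is not methylated by the phosphonate esters.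

Step 5
Reactants: 8 methyl 2-(3-bromo-4-methoxybenzyl)-4-hydroxy-3-methoxybenzoate
Product: 9 methyl 5-bromo-2-(3-bromo-4-methoxybenzyl)-4-hydroxy-3-methoxybenzoate
Conditions: NBS (1.05 equiv), MeCN, 0 → 25 °C, dark
Reagents that add atoms: N-bromosuccinimide, O=C1CCC(=O)N1Br
Why: Electrophilic aromatic bromination ortho to a phenol, as in the bromination of vanillates; C5 is the only free site ortho or para to the C4 hydroxyl, ring B is a less reactive bromoanisole, and ionic conditions in the dark should spare the diarylmethane CH2.

Step 6
Reactants: 9 methyl 5-bromo-2-(3-bromo-4-methoxybenzyl)-4-hydroxy-3-methoxybenzoate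
Product: 10 methyl 5-bromo-2-(3-bromo-4-hydroxybenzyl)-3,4-dihydroxybenzoate
Conditions: BBr3 (5 equiv), CH2Cl2, −78 → 0 °C; ice–water
Reagents that add atoms: none
Why: Lewis acid cleavage of aryl methyl ethers by boron coordination and bromide attack on the methyl group; the conjugated, ortho-substituted methyl ester should survive at or below 0 °C, and no benzylic alcohol is present yet.

Step 7
Reactants: 10 methyl 5-bromo-2-(3-bromo-4-hydroxybenzyl)-3,4-dihydroxybenzoate
Product: 11 6-bromo-3-(3-bromo-4-hydroxybenzyl)-4-(hydroxymethyl)benzene-1,2-diol
Conditions: LiAlH4 (5 equiv), THF, 0 → 25 °C; aq. potassium sodium tartrate, pH 5–6, EtOAc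
Reagents that add atoms: none
Why: Hydride reduction of an ester to the primary alcohol in the presence of free phenols, which only consume hydride as aluminium phenoxides; keeping the temperature at or below 25 °C should spare the aryl bromides and avoid hydrogenolysis of the new benzylic C–O bond, and the near-neutral work-up protects the p-hydroxybenzyl alcohol.

## Compound list

1 | pyromeconic acid (3-hydroxy-4H-pyran-4-one) | O=c1ccocc1O | starting material
2 | 3-bromo-4-methoxybenzaldehyde | COc1ccc(C=O)cc1Br | starting material
3 | 2-[(3-bromo-4-methoxyphenyl)(hydroxy)methyl]-3-hydroxy-4H-pyran-4-one (racemic) | O=c1ccoc(C(O)c2ccc(OC)c(Br)c2)c1O | intermediate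
4 | 2-(3-bromo-4-methoxybenzyl)-3-hydroxy-4H-pyran-4-one | O=c1ccoc(Cc2ccc(OC)c(Br)c2)c1O | intermediate
5 | 2-(3-bromo-4-methoxybenzyl)-3-methoxy-4H-pyran-4-one | COc1c(Cc2ccc(OC)c(Br)c2)occc1=O | intermediate
6 | trimethyl phosphonoacetate | COC(=O)CP(=O)(OC)OC | starting material
7 | methyl (3Z)-8-(3-bromo-4-methoxyphenyl)-2-(dimethoxyphosphoryl)-6-methoxy-5,7-dioxooct-3-enoate (present in the flask as its sodium enolate; configuration at C2 and C6 undefined; not isolated) | COC(=O)C(P(=O)(OC)OC)/C=C\C(=O)C(OC)C(=O)Cc1ccc(OC)c(Br)c1 | intermediate
8 | methyl 2-(3-bromo-4-methoxybenzyl)-4-hydroxy-3-methoxybenzoate | COC(=O)c1ccc(O)c(OC)c1Cc1ccc(OC)c(Br)c1 | intermediate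
9 | methyl 5-bromo-2-(3-bromo-4-methoxybenzyl)-4-hydroxy-3-methoxybenzoate | COC(=O)c1cc(Br)c(O)c(OC)c1Cc1ccc(OC)c(Br)c1 | intermediate
10 | methyl 5-bromo-2-(3-bromo-4-hydroxybenzyl)-3,4-dihydroxybenzoate | COC(=O)c1cc(Br)c(O)c(O)c1Cc1ccc(O)c(Br)c1 | intermediate
11 | 6-bromo-3-(3-bromo-4-hydroxybenzyl)-4-(hydroxymethyl)benzene-1,2-diol | OCc1cc(Br)c(O)c(O)c1Cc1ccc(O)c(Br)c1 | target

## Step count and least certain steps

Total step count: 7. Longest linear sequence: 7 steps (1 to 11).

**Step 4 (key step, Proposed new method).** Three processes are most likely to defeat it.
- The conjugate addition may fail because the pyranone has partial aromatic character, leaving only reversible deprotonation of the benzylic methylene of 5 and self-condensation.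
- The ring-opened dienolate may be diverted by O-acylative lactonization onto the ester instead of attacking the ketone through carbon.
- The product phenoxide may be methylated by the phosphonate esters, which would erase the O3/O4 differentiation.

The fallback keeps pyranone 5 but uses the established ring transformation of 4-pyranones with a nitroalkane, then converts the nitro group into the ester. It sets out from 5 and comes back at 8.
- Heating 5 with nitromethane (C[N+](=O)[O-]) and KOtBu in t-BuOH should give 3-(3-bromo-4-methoxybenzyl)-2-methoxy-4-nitrophenol F1 by conjugate addition, ring opening and nitro-aldol closure.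
- Fe and NH4Cl in aqueous ethanol reduce the nitro group to 4-amino-3-(3-bromo-4-methoxybenzyl)-2-methoxyphenol F2 without touching the aryl bromide.
- Diazotization (NaNO2, aq. HCl, 0 °C) gives 2-(3-bromo-4-methoxybenzyl)-4-hydroxy-3-methoxybenzenediazonium chloride F3, which KI converts into 3-(3-bromo-4-methoxybenzyl)-4-iodo-2-methoxyphenol F4.
- Methoxycarbonylation (CO 1 atm, MeOH, Et3N, PdCl2(PPh3)2, 60 °C), selective for the C–I bond over the C–Br bonds, returns to the route at 8.

**Step 1.** The aldol equilibrium with an electron-rich aromatic aldehyde may lie on the side of the components, so that the adduct reverts on work-up. The carbinol may also dehydrate to a quinone-methide-like species that captures a second pyranone.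

The fallback reverses the polarity of the bond formation, so the pyranone becomes the electrophile. It sets out from 1 and comes back at 5.
- Hydroxymethylation of 1 with aqueous formaldehyde and NaOH gives 3-hydroxy-2-(hydroxymethyl)-4H-pyran-4-one F5.
- Selective methylation of the acidic enolic hydroxyl (MeI, K2CO3, acetone) gives 2-(hydroxymethyl)-3-methoxy-4H-pyran-4-one F6.
- MnO2 in CH2Cl2 oxidizes the allylic-type alcohol to 3-methoxy-4-oxo-4H-pyran-2-carbaldehyde F7.
- (3-Bromo-4-methoxyphenyl)magnesium chloride F8 is made from commercial 2-bromo-4-iodoanisole (COc1ccc(I)cc1Br) by selective iodine–magnesium exchange with iPrMgCl·LiCl at −20 °C. It adds to the aldehyde at −78 °C to give racemic 2-[(3-bromo-4-methoxyphenyl)(hydroxy)methyl]-3-methoxy-4H-pyran-4-one F9.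
- Ionic hydrogenation as in step 2 (Et3SiH, CF3CO2H, CH2Cl2) then delivers 5.

**Step 7.** Three things may go wrong:
- over-reduction by hydrogenolysis of the new benzylic C–O bond through the aluminium phenoxide and its quinone methide;
- slow reduction of the electron-rich, insoluble triphenoxide, which tempts warming and with it hydrodebromination;
- loss on work-up through chelation, oxidation or acid-induced ionization.

The fallback changes the order so that the ester is reduced while only one phenol is free, and the hydroxymethyl group is regenerated by solvolysis at the end. It sets out from 9 and comes back at 11.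
- LiAlH4 (3 equiv, THF, 0 °C) reduces 9 to 6-bromo-3-(3-bromo-4-methoxybenzyl)-4-(hydroxymethyl)-2-methoxyphenol F10.
- BBr3 (6 equiv, CH2Cl2, −78 → 0 °C) cleaves both methyl ethers and turns the hydroxymethyl group into the bromomethyl group of 6-bromo-3-(3-bromo-4-hydroxybenzyl)-4-(bromomethyl)benzene-1,2-diol F11.
- Stirring F11 in acetone–water with NaHCO3 at 25 °C hydrolyses the benzylic bromide through the p-quinone methide and gives 11.

## Further compounds

F1 | step 4 | 3-(3-bromo-4-methoxybenzyl)-2-methoxy-4-nitrophenol | COc1c(O)ccc([N+](=O)[O-])c1Cc1ccc(OC)c(Br)c1
F2 | step 4 | 4-amino-3-(3-bromo-4-methoxybenzyl)-2-methoxyphenol | COc1c(O)ccc(N)c1Cc1ccc(OC)c(Br)c1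
F3 | step 4 | 2-(3-bromo-4-methoxybenzyl)-4-hydroxy-3-methoxybenzenediazonium chloride | COc1c(O)ccc([N+]#N)c1Cc1ccc(OC)c(Br)c1.[Cl-]
F4 | step 4 | 3-(3-bromo-4-methoxybenzyl)-4-iodo-2-methoxyphenol | COc1c(O)ccc(I)c1Cc1ccc(OC)c(Br)c1
F5 | step 1 | 3-hydroxy-2-(hydroxymethyl)-4H-pyran-4-one | O=c1ccoc(CO)c1O
F6 | step 1 | 2-(hydroxymethyl)-3-methoxy-4H-pyran-4-one | COc1c(CO)occc1=O
F7 | step 1 | 3-methoxy-4-oxo-4H-pyran-2-carbaldehyde | COc1c(C=O)occc1=O
F8 | step 1 | (3-bromo-4-methoxyphenyl)magnesium chloride | COc1ccc([Mg]Cl)cc1Br
F9 | step 1 | 2-[(3-bromo-4-methoxyphenyl)(hydroxy)methyl]-3-methoxy-4H-pyran-4-one (racemic) | COc1c(C(O)c2ccc(OC)c(Br)c2)occc1=O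
F10 | step 7 | 6-bromo-3-(3-bromo-4-methoxybenzyl)-4-(hydroxymethyl)-2-methoxyphenol | OCc1cc(Br)c(O)c(OC)c1Cc1ccc(OC)c(Br)c1
F11 | step 7 | 6-bromo-3-(3-bromo-4-hydroxybenzyl)-4-(bromomethyl)benzene-1,2-diol | BrCc1cc(Br)c(O)c(O)c1Cc1ccc(O)c(Br)c1
A1 | alternative 1 | 4-bromo-2-({[1-(3-bromo-4-triisopropylsilyloxyphenyl)prop-2-yn-1-yl]oxy}methyl)furan (racemic) | C#CC(OCc1cc(Br)co1)c1ccc(O[Si](C(C)C)(C(C)C)C(C)C)c(Br)c1
A2 | alternative 1 | 6-bromo-3-(3-bromo-4-triisopropylsilyloxyphenyl)-1,3-dihydroisobenzofuran-4-ol (racemic) | Oc1cc(Br)cc2c1C(c1ccc(O[Si](C(C)C)(C(C)C)C(C)C)c(Br)c1)OC2
A3 | alternative 2 | 4-bromo-2,3-dimethoxy-6-(trimethylsilyl)phenyl trifluoromethanesulfonate | COc1c(OC)c(Br)cc([Si](C)(C)C)c1OS(=O)(=O)C(F)(F)F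
A4 | alternative 2 | tert-butyl isocyanide | CC(C)(C)[N+]#[C-]
A5 | alternative 2 | N-tert-butyl-6-bromo-3-(3-bromo-4-methoxyphenyl)-4,5-dimethoxy-3H-isobenzofuran-1-imine (racemic) | CC(C)(C)N=C1OC(c2ccc(OC)c(Br)c2)c2c(OC)c(OC)c(Br)cc21
A6 | alternative 3 | 5-(3-bromo-4-methoxyphenyl)pentane-2,3-dione | CC(=O)C(=O)CCc1ccc(OC)c(Br)c1
A7 | alternative 3 | (3Z)-5-(3-bromo-4-methoxyphenyl)-2,3-bis(trimethylsilyloxy)penta-1,3-diene | C=C(O[Si](C)(C)C)/C(O[Si](C)(C)C)=C/Cc1ccc(OC)c(Br)c1
A8 | alternative 3 | methyl propiolate | C#CC(=O)OC
A9 | alternative 3 | methyl 2-(3-bromo-4-methoxybenzyl)-3,4-bis(trimethylsilyloxy)benzoate | COC(=O)c1ccc(O[Si](C)(C)C)c(O[Si](C)(C)C)c1Cc1ccc(OC)c(Br)c1
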